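The cis-fused α-methyl-γ-lactone and the seven-membered carbocycle (C1, C5–C10) are cut together. The ring bond C6–C7, the bond C11–C12 and the lactone bond O–C12 all come from one titanocene-mediated carbonylative [2+2+1] of a C6 aldehyde, a (Z)-C7=C11 alkene and CO. The step exploits the fact that the lactone shares exactly the C6–C7 edge with the carbocycle, so both rings and the stereocentres C6, C7 and C11 form together. The precursor is an open-chain (Z)-hept-5-en-2-yl aldehyde on a tartrate-derived trans-dioxolane (C1/C5 acetonide) that carries C2 as a silyloxymethyl group.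

Key step: step 8

Remark on the chemistry: atom numbers follow the target (ring C1 tertiary carbinol, C5 acyloxy carbon, C6 lactone O–CH, C7–C9, C10 methyl-bearing; chain C2 ketone, C3, C4 carbinol; lactone C11 methyl-bearing, C12 carbonyl). Geometrically pure (E)-but-2-en-1-ol and (Z)-1-bromoprop-1-ene are assumed. A free C2 carbinol cis to a C6 ester on the dioxolane cannot be kept open, so it is closed to a lactone on purpose (step 3) and reopened as an N-methoxy-N-methylamide (step 4).

Step 1
Reactants: 1 dimethyl (4R,5R)-2,2-dimethyl-1,3-dioxolane-4,5-dicarboxylate (acetonide of dimethyl L-tartrate); 2 (E)-but-2-en-1-ol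
Product: 3 di[(E)-but-2-en-1-yl] (4R,5R)-2,2-dimethyl-1,3-dioxolane-4,5-dicarboxylate
Conditions: 2 (6 equiv), Bu2SnO (10 mol %), toluene, reflux, MeOH removed over 5 Å sieves
Reagents that add atoms: none
Why: Tin-mediated transesterification under neutral conditions exchanges both methyl esters without touching the acetal or the α-stereocentres, and the C2-symmetric diester makes the later enolisation unambiguous.

Step 2
Reactants: 3 di[(E)-but-2-en-1-yl] (4R,5R)-2,2-dimethyl-1,3-dioxolane-4,5-dicarboxylate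
Product: 6 (4S,5R)-5-{[(E)-but-2-en-1-yloxy]carbonyl}-4-[(2S)-but-3-en-2-yl]-2,2-dimethyl-1,3-dioxolane-4-carboxylic acid, via silyl ketene acetal 4 (not isolated), via trimethylsilyl ester 5 (not isolated)
Conditions: LiN(i-Pr)2 (1.1 equiv), THF, −78 °C; Me3SiCl/Et3N, −78 → 25 °C, then 55 °C; aq. citric acid
Reagents that add atoms: none
Why: Ireland–Claisen rearrangement: the chelated lithium enolate (enolate oxygen syn to the ring oxygen) is silylated and the (E)-butenyl unit is delivered through a chair transition state to the ketene acetal face anti to the C5 ester, which sets C1, while the ketene acetal geometry together with the E-alkene sets C10; the endocyclic C5–O bond lies orthogonal to the enolate π-system, which disfavours β-elimination.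

Step 3
Reactants: 6 (4S,5R)-5-{[(E)-but-2-en-1-yloxy]carbonyl}-4-[(2S)-but-3-en-2-yl]-2,2-dimethyl-1,3-dioxolane-4-carboxylic acid
Product: 9 (3aR,6aR)-6a-[(2S)-but-3-en-2-yl]-2,2-dimethyldihydrofuro[3,4-d][1,3]dioxol-4(3aH)-one, via isobutyl carbonic anhydride 7 (not isolated), via hydroxy ester 8 (not isolated)
Conditions: i-BuOCOCl, N-methylmorpholine, THF, −15 °C; NaBH4, H2O, 0 °C, short contact, then 25 °C
Reagents that add atoms: none
Why: Mixed-anhydride activation makes the hindered acid the most electrophilic carbonyl, so borohydride reduces it selectively beside the ester and both alkenes, and the new C2 alkoxide, cis to the C6 ester on the dioxolane, lactonises in the flask, which differentiates the two carboxyl carbons for good.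

Step 4
Reactants: 9 (3aR,6aR)-6a-[(2S)-but-3-en-2-yl]-2,2-dimethyldihydrofuro[3,4-d][1,3]dioxol-4(3aH)-one
Product: 10 (4R,5R)-5-[(2S)-but-3-en-2-yl]-5-(hydroxymethyl)-N-methoxy-N,2,2-trimethyl-1,3-dioxolane-4-carboxamide
Conditions: MeNH(OMe)·HCl, AlMe3, CH2Cl2, 0 → 25 °C; aq. KNaC4H4O6; crude product used at once
Reagents that add atoms: N,O-dimethylhydroxylamine hydrochloride, CNOC.Cl
Why: Aluminium amide aminolysis of a γ-lactone opens the ring at C6 under non-basic conditions that leave the α-alkoxy centre C5 untouched.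

Step 5
Reactants: 10 (4R,5R)-5-[(2S)-but-3-en-2-yl]-5-(hydroxymethyl)-N-methoxy-N,2,2-trimethyl-1,3-dioxolane-4-carboxamide
Product: 11 (4R,5R)-5-[(2S)-but-3-en-2-yl]-5-({[tert-butyl(dimethyl)silyl]oxy}methyl)-N-methoxy-N,2,2-trimethyl-1,3-dioxolane-4-carboxamide
Conditions: t-BuMe2SiOTf, 2,6-lutidine, CH2Cl2, −78 → 0 °C
Reagents that add atoms: tert-butyldimethylsilyl trifluoromethanesulfonate, CC(C)(C)[Si](C)(C)OS(=O)(=O)C(F)(F)F
Why: Silylation with the silyl triflate is fast enough at low temperature to cap the neopentyl-type carbinol before it can close back onto the amide.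

Step 6
Reactants: 11 (4R,5R)-5-[(2S)-but-3-en-2-yl]-5-({[tert-butyl(dimethyl)silyl]oxy}methyl)-N-methoxy-N,2,2-trimethyl-1,3-dioxolane-4-carboxamide; 12 (Z)-1-bromoprop-1-ene
Product: 14 (4R,5R)-5-({[tert-butyl(dimethyl)silyl]oxy}methyl)-5-[(2S,5Z)-hept-5-en-2-yl]-N-methoxy-N,2,2-trimethyl-1,3-dioxolane-4-carboxamide, via B-alkyl-9-borabicyclononane 13 (not isolated)
Conditions: 9-BBN, THF, 0 → 25 °C; then 12 (3 equiv), Pd(dppf)Cl2 (5 mol %), K3PO4 aq., DMF, 25 °C, closed vessel
Reagents that add atoms: none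
Why: Anti-Markovnikov hydroboration of the only alkene followed by B-alkyl Suzuki–Miyaura coupling, which retains the (Z)-geometry of the alkenyl bromide and leaves the amide and silyl ether alone.

Step 7
Reactants: 14 (4R,5R)-5-({[tert-butyl(dimethyl)silyl]oxy}methyl)-5-[(2S,5Z)-hept-5-en-2-yl]-N-methoxy-N,2,2-trimethyl-1,3-dioxolane-4-carboxamide
Product: 15 (4R,5R)-5-({[tert-butyl(dimethyl)silyl]oxy}methyl)-5-[(2S,5Z)-hept-5-en-2-yl]-2,2-dimethyl-1,3-dioxolane-4-carbaldehyde
Conditions: i-Bu2AlH, THF, −78 °C; aq. KNaC4H4O6, 0 °C; used directly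
Reagents that add atoms: none
Why: The stable N-methoxy-N-methyl chelate stops hydride reduction at the aldehyde oxidation state, and the cold neutral work-up avoids epimerisation at C5.

Step 8
Reactants: 15 (4R,5R)-5-({[tert-butyl(dimethyl)silyl]oxy}methyl)-5-[(2S,5Z)-hept-5-en-2-yl]-2,2-dimethyl-1,3-dioxolane-4-carbaldehyde
Product: 18 tricyclic acetonide lactone (target numbering 1R,5S,6R,7S,10S,11R; C2 as tert-butyldimethylsilyloxymethyl), via oxatitanacyclopentane 16 (not isolated), via acyl titanacycle 17 (not isolated)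
Conditions: Cp2Ti(PMe3)2 (1.1 equiv, made beforehand from Cp2TiCl2, Mg, PMe3), toluene, 0.02 M, 25 °C; then CO (1.2 atm), 25 → 70 °C
Reagents that add atoms: carbon monoxide, [C-]#[O+]
Why: Proposed new method: the divalent titanium centre loses phosphine, binds the C6 aldehyde side-on and inserts the tethered C7=C11 alkene to give oxatitanacyclopentane 16 (C6–C7 bond), CO inserts into the Ti–C11 bond to give 17, and C12–O reductive elimination releases the lactone and Cp2Ti(CO)2; the closest known reaction is the titanocene-mediated hetero-Pauson–Khand cyclocarbonylation of unsaturated aldehydes and ketones to fused γ-butyrolactones, established for five- and six-membered carbocycles but not for seven. The carbocycle closes by 7-exo C–C bond formation (exo at both the carbonyl and the alkene) inside the metal coordination sphere, and the lactone closes by contraction of the six-membered acyl titanacycle to the five-membered ring in the reductive elimination. C6 and C7 are cis because both sit in the same five-membered metallacycle, and C11 follows from the (Z)-alkene by syn addition and CO insertion with retention, which puts its methyl cis to C8. C6 relative to C5 is set by the dioxolane: the bulky Cp2Ti–(O=CH) unit should sit over the C5–H and away from the quaternary C1, so C7 bonds anti to the C5–O bond and the C6 oxygen ends trans to the C5 oxygen. The step needs ring closure to beat bimolecular aldehyde coupling and cleavage of the C5–O bond, which the trans-dioxolane (C6 and C10 held gauche), the fully substituted C1 and dilution are meant to secure.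

Step 9
Reactants: 18 tricyclic acetonide lactone (C2 as tert-butyldimethylsilyloxymethyl)
Product: 19 tricyclic acetonide lactone with C2 as hydroxymethyl (target numbering 1R,5S,6R,7S,10S,11R)
Conditions: HF·pyridine, pyridine, THF, 0 → 25 °C
Reagents that add atoms: none
Why: Pyridine-buffered fluoride cleaves the primary silyl ether without base that could epimerise C11 and without acid strong enough to open the acetonide.

Step 10
Reactants: 19 tricyclic acetonide lactone with C2 as hydroxymethyl
Product: 20 tricyclic acetonide lactone with C2 as formyl (target numbering 1S,5S,6R,7S,10S,11R)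
Conditions: Dess–Martin periodinane, pyridine, CH2Cl2, 0 → 25 °C
Reagents that add atoms: none
Why: Dess–Martin oxidation of a primary alcohol gives an aldehyde that has no α-hydrogen and so cannot enolise or epimerise.

Step 11
Reactants: 21 (R)-2-methyloxirane
Product: 22 (2R)-1-(phenylsulfonyl)propan-2-ol
Conditions: PhSO2Na, H2O, 60 °C, sealed tube
Reagents that add atoms: sodium benzenesulfinate, [Na+].[O-]S(=O)c1ccccc1
Why: The sulfinate sulfur opens the epoxide at the unsubstituted carbon (SN2), so the stereocentre, the future C4, is not involved and keeps its (R)-configuration.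

Step 12
Reactants: 22 (2R)-1-(phenylsulfonyl)propan-2-ol
Product: 23 tert-butyl(dimethyl){[(2R)-1-(phenylsulfonyl)propan-2-yl]oxy}silane
Conditions: t-BuMe2SiCl, imidazole, DMF, 25 °C
Reagents that add atoms: tert-butyldimethylsilyl chloride, CC(C)(C)[Si](C)(C)Cl
Why: Standard silylation of a secondary alcohol blocks the C4 oxygen through the carbanion and acylation steps.

Step 13
Reactants: 20 tricyclic acetonide lactone with C2 as formyl; 23 tert-butyl(dimethyl){[(2R)-1-(phenylsulfonyl)propan-2-yl]oxy}silane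
Product: 25 β-hydroxy sulfone (C2 carbinol and C3 sulfonyl epimers; C4 R; ring as in 20), via α-lithio sulfone 24 (not isolated)
Conditions: 23 (1.5 equiv), n-BuLi (1.4 equiv), THF, −78 °C; then 20, −78 °C; AcOH in THF at −78 °C
Reagents that add atoms: none
Why: Addition of an α-sulfonyl carbanion to an aldehyde at −78 °C, where carbonyl addition should outrun both loss of silanolate from the carbanion and proton transfer from the lactone; the two new centres (C2, C3) are erased later.

Step 14
Reactants: 25 β-hydroxy sulfone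
Product: 26 β-keto sulfone (C2 ketone; C3 sulfonyl epimers)
Conditions: Dess–Martin periodinane, pyridine, CH2Cl2, 25 °C
Reagents that add atoms: none
Why: Dess–Martin oxidation converts both carbinol epimers into the same β-keto sulfone under near-neutral conditions.

Step 15
Reactants: 26 β-keto sulfone
Product: 27 acetonide-protected ketone with C4 tert-butyldimethylsilyl ether (target numbering 1S,4R,5S,6R,7S,10S,11R)
Conditions: SmI2 (2.2 equiv), THF/MeOH (10:1), −78 °C
Reagents that add atoms: none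
Why: Single-electron reductive cleavage of the activated C–S bond of a β-keto sulfone, with methanol protonating the samarium enolate at −78 °C before it can expel the β-silyloxy group; the sulfonyl group is reduced far faster than the α-alkoxy C1–O bond.

Step 16
Reactants: 27 acetonide-protected ketone with C4 tert-butyldimethylsilyl ether
Product: 28 C1,C5-diol with C4 tert-butyldimethylsilyl ether (target numbering 1S,4R,5S,6R,7S,10S,11R)
Conditions: AcOH/THF/H2O (3:1:1), 40 °C
Reagents that add atoms: none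
Why: The strained trans-fused dioxolane should hydrolyse under mild aqueous acid that a secondary tert-butyldimethylsilyl ether tolerates, which unmasks the C1 and C5 hydroxyls.

Step 17
Reactants: 28 C1,C5-diol with C4 tert-butyldimethylsilyl ether; 29 angelic acid, (Z)-2-methylbut-2-enoic acid
Product: 31 C5 angelate with C4 tert-butyldimethylsilyl ether, via angelic trichlorobenzoic anhydride 30 (not isolated)
Conditions: 29, 2,4,6-Cl3C6H2COCl, Et3N, toluene, 25 °C; then 28, 80 °C
Reagents that add atoms: none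
Why: Yamaguchi-type acyl transfer from the mixed anhydride, run without a nucleophilic catalyst, acylates the secondary C5 hydroxyl in preference to the tertiary C1 hydroxyl and keeps the (Z)-geometry of the angeloyl group.

Step 18
Reactants: 31 C5 angelate with C4 tert-butyldimethylsilyl ether
Product: 32 CNP0321985.1, (3R,3aS,6S,7S,8S,8aR)-7-hydroxy-7-[(3R)-3-hydroxybutanoyl]-3,6-dimethyl-2-oxooctahydro-2H-cyclohepta[b]furan-8-yl (2Z)-2-methylbut-2-enoate
Conditions: HF·pyridine, THF, 0 → 25 °C
Reagents that add atoms: none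
Why: Acidic fluoride removes the last silyl ether without base, so the β-hydroxy ketone, the α-ketol, the angelate geometry and C11 are not put at risk.

Compound list
1 | dimethyl (4R,5R)-2,2-dimethyl-1,3-dioxolane-4,5-dicarboxylate | COC(=O)[C@@H]1OC(C)(C)O[C@H]1C(=O)OC | starting material
2 | (E)-but-2-en-1-ol | C/C=C/CO | starting material
3 | di[(E)-but-2-en-1-yl] (4R,5R)-2,2-dimethyl-1,3-dioxolane-4,5-dicarboxylate | C/C=C/COC(=O)[C@@H]1OC(C)(C)O[C@H]1C(=O)OC/C=C/C | intermediate
4 | (E)-but-2-en-1-yl (4R)-5-{[(E)-but-2-en-1-yloxy](trimethylsilyloxy)methylidene}-2,2-dimethyl-1,3-dioxolane-4-carboxylate, silyloxy group cis to the ring oxygen | C/C=C/CO/C(O[Si](C)(C)C)=C1/OC(C)(C)O[C@H]1C(=O)OC/C=C/C | intermediate (not isolated)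
5 | trimethylsilyl ester of acid 6 | C[Si](C)(C)OC(=O)[C@@]1([C@@H](C)C=C)OC(C)(C)O[C@H]1C(=O)OC/C=C/C | intermediate (not isolated)
6 | (4S,5R)-5-{[(E)-but-2-en-1-yloxy]carbonyl}-4-[(2S)-but-3-en-2-yl]-2,2-dimethyl-1,3-dioxolane-4-carboxylic acid | OC(=O)[C@@]1([C@@H](C)C=C)OC(C)(C)O[C@H]1C(=O)OC/C=C/C | intermediate
7 | mixed anhydride of acid 6 with isobutyl carbonic acid | CC(C)COC(=O)OC(=O)[C@@]1([C@@H](C)C=C)OC(C)(C)O[C@H]1C(=O)OC/C=C/C | intermediate (not isolated)
8 | (E)-but-2-en-1-yl (4R,5R)-5-[(2S)-but-3-en-2-yl]-5-(hydroxymethyl)-2,2-dimethyl-1,3-dioxolane-4-carboxylate | OC[C@@]1([C@@H](C)C=C)OC(C)(C)O[C@H]1C(=O)OC/C=C/C | intermediate (not isolated)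
9 | (3aR,6aR)-6a-[(2S)-but-3-en-2-yl]-2,2-dimethyldihydrofuro[3,4-d][1,3]dioxol-4(3aH)-one | O1C[C@@]2([C@@H](C)C=C)OC(C)(C)O[C@H]2C1=O | intermediate
10 | (4R,5R)-5-[(2S)-but-3-en-2-yl]-5-(hydroxymethyl)-N-methoxy-N,2,2-trimethyl-1,3-dioxolane-4-carboxamide | OC[C@@]1([C@@H](C)C=C)OC(C)(C)O[C@H]1C(=O)N(C)OC | intermediate
11 | (4R,5R)-5-[(2S)-but-3-en-2-yl]-5-({[tert-butyl(dimethyl)silyl]oxy}methyl)-N-methoxy-N,2,2-trimethyl-1,3-dioxolane-4-carboxamide | CC(C)(C)[Si](C)(C)OC[C@@]1([C@@H](C)C=C)OC(C)(C)O[C@H]1C(=O)N(C)OC | intermediate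
12 | (Z)-1-bromoprop-1-ene | C/C=C\Br | starting material
13 | B-alkyl-9-borabicyclo[3.3.1]nonane from 11, boron on C8 | CC(C)(C)[Si](C)(C)OC[C@@]1([C@@H](C)CCB2C3CCCC2CCC3)OC(C)(C)O[C@H]1C(=O)N(C)OC | intermediate (not isolated)
14 | (4R,5R)-5-({[tert-butyl(dimethyl)silyl]oxy}methyl)-5-[(2S,5Z)-hept-5-en-2-yl]-N-methoxy-N,2,2-trimethyl-1,3-dioxolane-4-carboxamide | CC(C)(C)[Si](C)(C)OC[C@@]1([C@@H](C)CC/C=C\C)OC(C)(C)O[C@H]1C(=O)N(C)OC | intermediate
15 | (4R,5R)-5-({[tert-butyl(dimethyl)silyl]oxy}methyl)-5-[(2S,5Z)-hept-5-en-2-yl]-2,2-dimethyl-1,3-dioxolane-4-carbaldehyde (precursor of the key step) | CC(C)(C)[Si](C)(C)OC[C@@]1([C@@H](C)CC/C=C\C)OC(C)(C)O[C@H]1C=O | intermediate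
16 | bis(cyclopentadienyl) oxatitanacyclopentane, Ti bound to the C6 oxygen and to C11, C6–C7 bond formed | CC1(C)O[C@H]2[C@@H]3O[Ti+2][C@H](C)[C@@H]3CC[C@H](C)[C@@]2(O1)CO[Si](C)(C)C(C)(C)C.c1cc[cH-]c1.c1cc[cH-]c1 | intermediate (not isolated)
17 | bis(cyclopentadienyl) acyl titanacycle, CO inserted between Ti and C11 | CC1(C)O[C@H]2[C@@H]3O[Ti+2]C(=O)[C@H](C)[C@@H]3CC[C@H](C)[C@@]2(O1)CO[Si](C)(C)C(C)(C)C.c1cc[cH-]c1.c1cc[cH-]c1 | intermediate (not isolated)
18 | tricyclic lactone: seven-membered ring C1/C5–C10, cis-fused α-methyl-γ-lactone at C6–C7, trans-fused C1/C5 acetonide, C2 as CH2OSi(t-Bu)Me2 (1R,5S,6R,7S,10S,11R) | CC1(C)O[C@H]2[C@@H]3OC(=O)[C@H](C)[C@@H]3CC[C@H](C)[C@@]2(O1)CO[Si](C)(C)C(C)(C)C | intermediate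
19 | tricyclic acetonide lactone with C2 as CH2OH (1R,5S,6R,7S,10S,11R) | CC1(C)O[C@H]2[C@@H]3OC(=O)[C@H](C)[C@@H]3CC[C@H](C)[C@@]2(O1)CO | intermediate
20 | tricyclic acetonide lactone with C2 as CHO (1S,5S,6R,7S,10S,11R) | CC1(C)O[C@H]2[C@@H]3OC(=O)[C@H](C)[C@@H]3CC[C@H](C)[C@@]2(O1)C=O | intermediate
21 | (R)-2-methyloxirane | C[C@@H]1CO1 | starting material
22 | (2R)-1-(phenylsulfonyl)propan-2-ol | C[C@@H](O)CS(=O)(=O)c1ccccc1 | intermediate
23 | tert-butyl(dimethyl){[(2R)-1-(phenylsulfonyl)propan-2-yl]oxy}silane | C[C@@H](O[Si](C)(C)C(C)(C)C)CS(=O)(=O)c1ccccc1 | intermediate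
24 | α-lithio derivative of sulfone 23 | C[C@@H](O[Si](C)(C)C(C)(C)C)C([Li])S(=O)(=O)c1ccccc1 | intermediate (not isolated)
25 | β-hydroxy sulfone: tricyclic acetonide lactone with C1 bearing CH(OH)–CH(SO2Ph)–CH(OSi(t-Bu)Me2)CH3 (C2, C3 epimers; C4 R) | CC1(C)O[C@H]2[C@@H]3OC(=O)[C@H](C)[C@@H]3CC[C@H](C)[C@@]2(O1)C(O)C([C@@H](C)O[Si](C)(C)C(C)(C)C)S(=O)(=O)c1ccccc1 | intermediate
26 | β-keto sulfone: as 25 with C2 as ketone (C3 epimers; C4 R) | CC1(C)O[C@H]2[C@@H]3OC(=O)[C@H](C)[C@@H]3CC[C@H](C)[C@@]2(O1)C(=O)C([C@@H](C)O[Si](C)(C)C(C)(C)C)S(=O)(=O)c1ccccc1 | intermediate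
27 | tricyclic acetonide lactone with C1 bearing (3R)-3-(tert-butyldimethylsilyloxy)butanoyl (1S,4R,5S,6R,7S,10S,11R) | CC1(C)O[C@H]2[C@@H]3OC(=O)[C@H](C)[C@@H]3CC[C@H](C)[C@@]2(O1)C(=O)C[C@@H](C)O[Si](C)(C)C(C)(C)C | intermediate
28 | C1,C5-diol of the bicyclic lactone with C4 silyl ether (1S,4R,5S,6R,7S,10S,11R) | O[C@H]1[C@@H]2OC(=O)[C@H](C)[C@@H]2CC[C@H](C)[C@@]1(O)C(=O)C[C@@H](C)O[Si](C)(C)C(C)(C)C | intermediate
29 | angelic acid, (Z)-2-methylbut-2-enoic acid | C/C=C(/C)C(=O)O | starting material
30 | (Z)-2-methylbut-2-enoic 2,4,6-trichlorobenzoic anhydride | C/C=C(/C)C(=O)OC(=O)c1c(Cl)cc(Cl)cc1Cl | intermediate (not isolated)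
31 | C5 angelate of 28, C4 still silylated (1S,4R,5S,6R,7S,10S,11R) | C/C=C(/C)C(=O)O[C@H]1[C@@H]2OC(=O)[C@H](C)[C@@H]2CC[C@H](C)[C@@]1(O)C(=O)C[C@@H](C)O[Si](C)(C)C(C)(C)C | intermediate
32 | CNP0321985.1, (3R,3aS,6S,7S,8S,8aR)-7-hydroxy-7-[(3R)-3-hydroxybutanoyl]-3,6-dimethyl-2-oxooctahydro-2H-cyclohepta[b]furan-8-yl (2Z)-2-methylbut-2-enoate | C/C=C(/C)C(=O)O[C@H]1[C@@H]2OC(=O)[C@H](C)[C@@H]2CC[C@H](C)[C@@]1(O)C(=O)C[C@@H](C)O | target

Total step count: 18. Longest linear sequence: 16 (steps 1–10 and 13–18; steps 11–12 make the sulfone branch).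

Steps most likely to fail

Step 8 (Proposed new method). The titanacycle may not span the seven-membered ring, so that bimolecular reductive coupling of the aldehyde, reductive cleavage of the C5–O bond by the low-valent metal, or binding of the wrong aldehyde face takes over. Fallback with known reactions, closing the lactone first and the carbocycle second, from 11 back to 18: hydroboration of 11 as in step 6 followed by oxidation (9-BBN; NaBO3·4H2O) should give the primary C8 alcohol F1, and I2/PPh3/imidazole converts it into the primary iodide F2. CH2=CHMgBr at −78 °C turns the amide into the vinyl ketone F3. Luche reduction (NaBH4, CeCl3·7H2O, MeOH, −78 °C) under Felkin–Anh control should give the allylic alcohol F4 with the C6 oxygen syn to the C5 oxygen along the chain, which is trans in the later ring. Methacryloyl chloride/Et3N gives the methacrylate F5, and ring-closing metathesis with the second-generation Grubbs catalyst closes the α-methylbutenolide F6. Slow addition of Bu3SnH/AIBN in hot toluene at high dilution then closes the carbocycle by 7-exo addition of the C8 radical to C7 of the butenolide on the face of the tether (cis fusion), and hydrogen transfer to C11 from the convex face places the methyl cis to C8, which gives 18.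

Step 2. The enolate may fragment by loss of the ring alkoxide, a mixed ketene acetal geometry or a boat transition state may erode the C10 configuration, or the allyl unit may be delivered syn to the ester. Fallback, intermolecular and catalyst-controlled, from 1 and 2 back to 9: 2 and methyl chloroformate/pyridine give (E)-but-2-en-1-yl methyl carbonate F7, and 1 is converted with LiN(i-Pr)2/Me3SiCl at −78 °C into the silyl ketene acetal F8. Branched-selective iridium-catalysed allylic substitution of F7 by F8 ([Ir(cod)Cl]2, chiral phosphoramidite, fluoride activation; ligand enantiomer chosen for the required C10 configuration, attack anti to the C5 ester) should give the dimethyl diester F9. LiAlH4 reduces both esters to the diol F10, and TEMPO/PhI(OAc)2 oxidises the less hindered C6 carbinol and carries the lactol on to lactone 9, which also replaces step 3.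

Step 13. The lithiated sulfone may lose silanolate before it adds, the addition to the neopentyl-type aldehyde may revert, or the carbanion may deprotonate the lactone at C11. Fallback by aldol construction of C3–C4, from 20 back to 27: MeMgBr at −78 °C adds to 20 to give the C2 methyl carbinol F11, and Dess–Martin oxidation gives the methyl ketone F12, which can enolise only at the methyl group. Its diisopinocampheylboron enolate (Ipc2BCl, Et3N, Et2O; reagent enantiomer chosen for attack on the Si face of the aldehyde) adds to acetaldehyde at −78 °C to give the (4R)-β-hydroxy ketone F13, and t-BuMe2SiOTf/2,6-lutidine converts it into 27, which also bypasses steps 14 and 15.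

Further compounds
F1 | step 8 | (4R,5R)-5-({[tert-butyl(dimethyl)silyl]oxy}methyl)-5-[(2S)-4-hydroxybutan-2-yl]-N-methoxy-N,2,2-trimethyl-1,3-dioxolane-4-carboxamide | CC(C)(C)[Si](C)(C)OC[C@@]1([C@@H](C)CCO)OC(C)(C)O[C@H]1C(=O)N(C)OC
F2 | step 8 | (4R,5R)-5-({[tert-butyl(dimethyl)silyl]oxy}methyl)-5-[(2S)-4-iodobutan-2-yl]-N-methoxy-N,2,2-trimethyl-1,3-dioxolane-4-carboxamide | CC(C)(C)[Si](C)(C)OC[C@@]1([C@@H](C)CCI)OC(C)(C)O[C@H]1C(=O)N(C)OC
F3 | step 8 | 1-[(4R,5R)-5-({[tert-butyl(dimethyl)silyl]oxy}methyl)-5-[(2S)-4-iodobutan-2-yl]-2,2-dimethyl-1,3-dioxolan-4-yl]prop-2-en-1-one | CC(C)(C)[Si](C)(C)OC[C@@]1([C@@H](C)CCI)OC(C)(C)O[C@H]1C(=O)C=C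
F4 | step 8 | (1R)-1-[(4S,5R)-5-({[tert-butyl(dimethyl)silyl]oxy}methyl)-5-[(2S)-4-iodobutan-2-yl]-2,2-dimethyl-1,3-dioxolan-4-yl]prop-2-en-1-ol | CC(C)(C)[Si](C)(C)OC[C@@]1([C@@H](C)CCI)OC(C)(C)O[C@H]1[C@H](O)C=C
F5 | step 8 | 2-methylprop-2-enoate of F4 | CC(C)(C)[Si](C)(C)OC[C@@]1([C@@H](C)CCI)OC(C)(C)O[C@H]1[C@H](OC(=O)C(C)=C)C=C
F6 | step 8 | (5R)-5-[(4S,5R)-5-({[tert-butyl(dimethyl)silyl]oxy}methyl)-5-[(2S)-4-iodobutan-2-yl]-2,2-dimethyl-1,3-dioxolan-4-yl]-3-methylfuran-2(5H)-one | CC(C)(C)[Si](C)(C)OC[C@@]1([C@@H](C)CCI)OC(C)(C)O[C@H]1[C@@H]2OC(=O)C(C)=C2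
F7 | step 2 | (E)-but-2-en-1-yl methyl carbonate | C/C=C/COC(=O)OC
F8 | step 2 | methyl (4R)-5-[methoxy(trimethylsilyloxy)methylidene]-2,2-dimethyl-1,3-dioxolane-4-carboxylate | COC(O[Si](C)(C)C)=C1OC(C)(C)O[C@H]1C(=O)OC
F9 | step 2 | dimethyl (4S,5R)-4-[(2S)-but-3-en-2-yl]-2,2-dimethyl-1,3-dioxolane-4,5-dicarboxylate | COC(=O)[C@@]1([C@@H](C)C=C)OC(C)(C)O[C@H]1C(=O)OC
F10 | step 2 | {(4R,5S)-4-[(2S)-but-3-en-2-yl]-2,2-dimethyl-1,3-dioxolane-4,5-diyl}dimethanol | OC[C@@]1([C@@H](C)C=C)OC(C)(C)O[C@H]1CO
F11 | step 13 | tricyclic acetonide lactone with C1 bearing 1-hydroxyethyl (C2 epimers) | CC1(C)O[C@H]2[C@@H]3OC(=O)[C@H](C)[C@@H]3CC[C@H](C)[C@@]2(O1)C(C)O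
F12 | step 13 | tricyclic acetonide lactone with C1 bearing acetyl | CC1(C)O[C@H]2[C@@H]3OC(=O)[C@H](C)[C@@H]3CC[C@H](C)[C@@]2(O1)C(C)=O
F13 | step 13 | tricyclic acetonide lactone with C1 bearing (3R)-3-hydroxybutanoyl | CC1(C)O[C@H]2[C@@H]3OC(=O)[C@H](C)[C@@H]3CC[C@H](C)[C@@]2(O1)C(=O)C[C@@H](C)O
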